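**Retrosynthetic overview**

1. The two carboxylic acids are carried as methyl esters and released last. The C8 chain is then cut at C8(acyl)–C7, giving a 3-alkyl-5-methoxysalicylaldehyde and methyl (2Z,4Z)-hepta-2,4-dien-6-ynoate.
2. These are joined by rhodium-catalysed addition of the formyl C–H across the terminal alkyne (alkyne hydroacylation). Two electrophilic carbons (the formyl carbon and the alkyne terminus of a 2,4-dien-6-ynoate) are united after polarity reversal of the formyl carbon by C–H oxidative addition. One operation forms C8–C7, sets the 6E alkene and completes the trienone chain with the phenol unprotected.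
3. Enabling feature: the O–H on C2 of the benzene ring, ortho to C1 which carries the acyl carbon C8. The atoms O–C2–C1–C8 close a five-membered O–Rh–C(acyl) chelate that makes C–H activation easy and blocks decarbonylation.
4. Aldehyde: 2-bromo-4-methoxyphenol → boronic acid → enantioselective redox-relay Heck arylation of (E)-pent-3-en-1-ol (sets the (R) centre) → Wittig → ortho-formylation. Dienyne: methyl (Z)-3-iodoacrylate → reduction/Still–Gennari olefination → Negishi ethynylation.
5. Rings: none is formed in the route; the benzene ring comes with the first starting material.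

Key step: step 9

Assumption on step 3: the pyridine-oxazoline ligand enantiomer paired with the (E)-alkenol is taken to be the one that delivers the (R)-aldehyde; the sense is checked in the first run.

**Step 1**
Reactants: 1 2-bromo-4-methoxyphenol
Product: 2 2-bromo-4-methoxy-1-(methoxymethoxy)benzene
Conditions: MOMCl, i-Pr2NEt, CH2Cl2, 0 °C to rt
Reagents that add atoms: chloromethyl methyl ether, COCCl
Why: Base-mediated O-alkylation (MOM protection) of the phenol; the acetal should survive n-BuLi and the oxidative Heck conditions and is later removed by methanolysis that cannot alter a methyl ester.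

**Step 2**
Reactants: 2 2-bromo-4-methoxy-1-(methoxymethoxy)benzene
Product: 4 [5-methoxy-2-(methoxymethoxy)phenyl]boronic acid, via 5-methoxy-2-(methoxymethoxy)phenyllithium 3 (not isolated)
Conditions: n-BuLi, THF, −78 °C; B(Oi-Pr)3, −78 °C to rt; dilute aq. HCl to pH 5, 0 °C
Reagents that add atoms: triisopropyl borate, CC(C)OB(OC(C)C)OC(C)C; water, O
Why: Bromine–lithium exchange at −78 °C is faster than any ortho-lithiation, and trapping of the aryllithium by the borate followed by mild hydrolysis should give the boronic acid (lithiation–borylation).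

**Step 3**
Reactants: 4 [5-methoxy-2-(methoxymethoxy)phenyl]boronic acid; 5 (3E)-pent-3-en-1-ol
Product: 6 (4R)-4-[5-methoxy-2-(methoxymethoxy)phenyl]pentanal
Conditions: Pd(MeCN)2(OTs)2 (6 mol %), Cu(OTf)2 (6 mol %), the appropriate enantiomer of 4-tert-butyl-2-[5-(trifluoromethyl)pyridin-2-yl]-4,5-dihydrooxazole (13 mol %), 3 Å MS, DMF, O2 (1 atm), rt
Reagents that add atoms: none
Why: Enantioselective redox-relay oxidative Heck arylation of a homoallylic alcohol: the aryl group adds to C4 (remote from OH), palladium walks along the chain to C1 and leaves as the aldehyde, and the chiral pyridine-oxazoline ligand controls the face of migratory insertion and so sets the benzylic (R) centre.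

**Step 4**
Reactants: 6 (4R)-4-[5-methoxy-2-(methoxymethoxy)phenyl]pentanal
Product: 7 methyl (2E,6R)-6-[5-methoxy-2-(methoxymethoxy)phenyl]hept-2-enoate
Conditions: Ph3P=CHCO2Me, CH2Cl2, rt
Reagents that add atoms: methyl (triphenylphosphoranylidene)acetate, COC(=O)C=P(c1ccccc1)(c1ccccc1)c1ccccc1
Why: Wittig olefination with a stabilised ylide should give the (E)-enoate, and the stereocentre, which is γ to the aldehyde, is not touched.

**Step 5**
Reactants: 7 methyl (2E,6R)-6-[5-methoxy-2-(methoxymethoxy)phenyl]hept-2-enoate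
Product: 8 methyl (2E,6R)-6-(2-hydroxy-5-methoxyphenyl)hept-2-enoate
Conditions: HCl (1.25 M in MeOH), 40 °C
Reagents that add atoms: none
Why: Acid-catalysed acetal exchange (MOM cleavage) in methanol frees the phenol, while methanolysis of the methyl ester is degenerate.

**Step 6**
Reactants: 8 methyl (2E,6R)-6-(2-hydroxy-5-methoxyphenyl)hept-2-enoate
Product: 9 methyl (2E,6R)-6-(3-formyl-2-hydroxy-5-methoxyphenyl)hept-2-enoate
Conditions: MgCl2, Et3N, (CH2O)n, MeCN, 80 °C
Reagents that add atoms: paraformaldehyde (as formaldehyde), C=O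
Why: Magnesium-mediated ortho-formylation of a phenol (Casnati–Skattebøl reaction): the magnesium phenoxide delivers formaldehyde to the only free ortho position (the other ortho carbon bears the alkyl chain, the para carbon bears OMe), and a second formaldehyde takes up hydride to give the aldehyde.

**Step 7**
Reactants: 10 methyl (2Z)-3-iodoprop-2-enoate
Product: 12 methyl (2Z,4Z)-5-iodopenta-2,4-dienoate, via (2Z)-3-iodoprop-2-enal 11 (not isolated)
Conditions: i-Bu2AlH (1.05 equiv), CH2Cl2, −78 °C; MeOH, aq. KNaC4H4O6, cold extraction; crude enal added to (CF3CH2O)2P(O)CH2CO2Me, KN(SiMe3)2, 18-crown-6, THF, −78 °C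
Reagents that add atoms: methyl bis(2,2,2-trifluoroethyl)phosphonoacetate, COC(=O)CP(=O)(OCC(F)(F)F)OCC(F)(F)F
Why: Partial hydride reduction of the ester stops at the aldehyde because the tetrahedral aluminium intermediate is stable at −78 °C, and Still–Gennari olefination of the crude (Z)-enal under dissociating conditions should build the new 2Z alkene while the (Z)-iodoalkene is kept.

**Step 8**
Reactants: 12 methyl (2Z,4Z)-5-iodopenta-2,4-dienoate
Product: 13 methyl (2Z,4Z)-hepta-2,4-dien-6-ynoate
Conditions: HC≡CMgBr, ZnBr2, THF, 0 °C; then 12, Pd(PPh3)4 (5 mol %), THF, 0 °C to rt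
Reagents that add atoms: ethynylmagnesium bromide, C#C[Mg]Br
Why: Negishi coupling of the alkenyl iodide with ethynylzinc bromide under zerovalent palladium should give the terminal alkyne directly, with retention of both (Z)-alkenes and without touching the ester.

**Step 9**
Reactants: 9 methyl (2E,6R)-6-(3-formyl-2-hydroxy-5-methoxyphenyl)hept-2-enoate; 13 methyl (2Z,4Z)-hepta-2,4-dien-6-ynoate
Product: 14 methyl (2Z,4Z,6E)-8-{2-hydroxy-5-methoxy-3-[(2R,5E)-7-methoxy-7-oxohept-5-en-2-yl]phenyl}-8-oxoocta-2,4,6-trienoate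
Conditions: [Rh(cod)Cl]2 (2.5 mol %), dppf (5 mol %), Na2CO3 (10 mol %), toluene, 60 °C, 13 (1.3 equiv) added over 2 h
Reagents that add atoms: none
Why: Intermolecular rhodium-catalysed alkyne hydroacylation: carbonate turns the phenol into a rhodium phenoxide, the formyl C–H adds oxidatively to monovalent rhodium to give a five-membered O,C-chelated acyl rhodium hydride (trivalent rhodium) that is held against decarbonylation, the terminal alkyne inserts into Rh–H in a syn fashion with rhodium on the unsubstituted carbon C7, and C–C reductive elimination forms the C8–C7 bond. The closest known reaction type is the [Rh(cod)Cl]2/dppf/carbonate coupling of salicylaldehydes with terminal alkynes to 2-hydroxyaryl (E)-enones. No ring is closed and no stereocentre is formed; the one new stereo-element, the 6E alkene, follows from syn addition of acyl and hydride across the triple bond. The step needs linear regioselectivity, which the unsubstituted alkyne terminus and the bulky ferrocenyl bisphosphine should secure, and chemoselectivity for the alkyne over the three electron-poor internal alkenes, which insert far more slowly. It also needs the (2Z,4Z)-diene and the (R) centre to pass untouched, which the moderate temperature, the slow addition of the alkyne and the absence of any acidic site next to the stereocentre should secure.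

**Step 10**
Reactants: 14 methyl (2Z,4Z,6E)-8-{2-hydroxy-5-methoxy-3-[(2R,5E)-7-methoxy-7-oxohept-5-en-2-yl]phenyl}-8-oxoocta-2,4,6-trienoate
Product: 15 (2Z,4Z,6E)-8-{3-[(2R,5E)-6-carboxyhex-5-en-2-yl]-2-hydroxy-5-methoxyphenyl}-8-oxoocta-2,4,6-trienoic acid
Conditions: LiOH (6 equiv), THF/H2O 3:1, 0 °C to 15 °C, dark, argon; cold 1 M HCl to pH 3, rapid extraction
Reagents that add atoms: lithium hydroxide, [Li+].[OH-]
Why: Saponification of both methyl esters; the phenoxide that forms first lowers the electrophilicity of the trienone towards hydroxide, and cold acidification should return the hydrogen-bonded 2-hydroxyaryl ketone with the alkene geometries and the remote stereocentre unchanged.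

**Compound list**

1 | 2-bromo-4-methoxyphenol | COc1ccc(O)c(Br)c1 | starting material
2 | 2-bromo-4-methoxy-1-(methoxymethoxy)benzene | COCOc1ccc(OC)cc1Br | intermediate
3 | 5-methoxy-2-(methoxymethoxy)phenyllithium | COCOc1ccc(OC)cc1[Li] | intermediate
4 | [5-methoxy-2-(methoxymethoxy)phenyl]boronic acid | COCOc1ccc(OC)cc1B(O)O | intermediate
5 | (3E)-pent-3-en-1-ol | C/C=C/CCO | starting material
6 | (4R)-4-[5-methoxy-2-(methoxymethoxy)phenyl]pentanal | COc1ccc(OCOC)c([C@H](C)CCC=O)c1 | intermediate
7 | methyl (2E,6R)-6-[5-methoxy-2-(methoxymethoxy)phenyl]hept-2-enoate | COc1ccc(OCOC)c([C@H](C)CC/C=C/C(=O)OC)c1 | intermediate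
8 | methyl (2E,6R)-6-(2-hydroxy-5-methoxyphenyl)hept-2-enoate | COc1ccc(O)c([C@H](C)CC/C=C/C(=O)OC)c1 | intermediate
9 | methyl (2E,6R)-6-(3-formyl-2-hydroxy-5-methoxyphenyl)hept-2-enoate | COc1cc(C=O)c(O)c([C@H](C)CC/C=C/C(=O)OC)c1 | intermediate
10 | methyl (2Z)-3-iodoprop-2-enoate | COC(=O)/C=C\I | starting material
11 | (2Z)-3-iodoprop-2-enal | O=C/C=C\I | intermediate
12 | methyl (2Z,4Z)-5-iodopenta-2,4-dienoate | COC(=O)/C=C\C=C/I | intermediate
13 | methyl (2Z,4Z)-hepta-2,4-dien-6-ynoate | COC(=O)/C=C\C=C/C#C | intermediate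
14 | methyl (2Z,4Z,6E)-8-{2-hydroxy-5-methoxy-3-[(2R,5E)-7-methoxy-7-oxohept-5-en-2-yl]phenyl}-8-oxoocta-2,4,6-trienoate | COc1cc(C(=O)/C=C/C=C\C=C/C(=O)OC)c(O)c([C@H](C)CC/C=C/C(=O)OC)c1 | intermediate
15 | (2Z,4Z,6E)-8-{3-[(2R,5E)-6-carboxyhex-5-en-2-yl]-2-hydroxy-5-methoxyphenyl}-8-oxoocta-2,4,6-trienoic acid | COc1cc(C(=O)/C=C/C=C\C=C/C(=O)O)c(O)c([C@H](C)CC/C=C/C(=O)O)c1 | target

**Step count and risks**

Total step count: 10. Longest linear sequence: 8 steps (steps 1 to 6, 9 and 10); steps 7 and 8 form the second branch.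

Three steps most likely to fail:

Step 9. The alkyne may insert into the rhodium hydride with the opposite orientation, so that the acyl group ends on C6 and a 1,1-disubstituted enone forms. The rhodium hydride may also isomerise the (2Z,4Z)-diene by reversible addition, or the alkyne may oligomerise. The fallback sets out from 13 and 9 and comes back at 14. Alkyne 13 is hydroborated with dicyclohexylborane (THF, 0 °C; boron on the terminal carbon, syn addition) to methyl (2Z,4Z,6E)-7-(dicyclohexylboranyl)hepta-2,4,6-trienoate F1. Boron-to-zinc exchange with Et2Zn (−78 °C to 0 °C) gives ethyl[(1E,3Z,5Z)-7-methoxy-7-oxohepta-1,3,5-trien-1-yl]zinc F2. This adds to aldehyde 9 (phenol first turned into its zinc phenoxide by one more equivalent of Et2Zn, cat. Me2NCH2CH2OH) to give methyl (2Z,4Z,6E)-8-hydroxy-8-{2-hydroxy-5-methoxy-3-[(2R,5E)-7-methoxy-7-oxohept-5-en-2-yl]phenyl}octa-2,4,6-trienoate F3 as both C8 epimers. MnO2 (CH2Cl2, rt) oxidises this benzylic, allylic alcohol to 14.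

Step 3. Transmetalation of the ortho-alkoxy, electron-rich boronic acid may be slow and lose out to protodeboronation, the aryl group may add to C3 instead of C4, or the facial selectivity may be too low. The fallback sets out from 4 and comes back at 7. Hayashi–Miyaura addition of 4 to ethyl (2E)-but-2-enoate (Rh(acac)(C2H4)2, the BINAP enantiomer that gives the (R)-ester, dioxane/H2O, 100 °C) gives ethyl (3R)-3-[5-methoxy-2-(methoxymethoxy)phenyl]butanoate F4. LiAlH4 (THF, 0 °C) reduces it to (3R)-3-[5-methoxy-2-(methoxymethoxy)phenyl]butan-1-ol F5. Appel-type iodination (iodine, PPh3, imidazole) gives 2-[(2R)-4-iodobutan-2-yl]-4-methoxy-1-(methoxymethoxy)benzene F6. Zinc insertion (Zn dust, LiCl, THF) gives {(3R)-3-[5-methoxy-2-(methoxymethoxy)phenyl]butyl}zinc iodide F7, and Negishi coupling with methyl (2E)-3-iodoprop-2-enoate (Pd(PPh3)4, THF) gives 7.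

Step 10. Hydroxide or the phenoxide may add reversibly to the trienone, which would erode the 2Z and 4Z geometry or close a chromanone, and the (2Z)-acid may lactonise onto C4 during acidification. The fallback replaces both methyl esters by 2-(trimethylsilyl)ethyl esters that are removed by fluoride; it sets out from 6 and 10 and comes back at 15.

- Aryl branch: aldehyde 6 is olefinated with 2-(trimethylsilyl)ethyl (triphenylphosphoranylidene)acetate to 2-(trimethylsilyl)ethyl (2E,6R)-6-[5-methoxy-2-(methoxymethoxy)phenyl]hept-2-enoate F8. The MOM ether is cleaved (aq. HCl, THF, 40 °C) to 2-(trimethylsilyl)ethyl (2E,6R)-6-(2-hydroxy-5-methoxyphenyl)hept-2-enoate F9. Formylation as in step 6 gives 2-(trimethylsilyl)ethyl (2E,6R)-6-(3-formyl-2-hydroxy-5-methoxyphenyl)hept-2-enoate F10.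
- Alkyne branch: crude enal 11 from 10 is olefinated with 2-(trimethylsilyl)ethyl bis(2,2,2-trifluoroethyl)phosphonoacetate to 2-(trimethylsilyl)ethyl (2Z,4Z)-5-iodopenta-2,4-dienoate F11. Ethynylation as in step 8 gives 2-(trimethylsilyl)ethyl (2Z,4Z)-hepta-2,4-dien-6-ynoate F12.
- Union and release: hydroacylation of F12 with F10 as in step 9 gives 2-(trimethylsilyl)ethyl (2Z,4Z,6E)-8-[2-hydroxy-5-methoxy-3-{(2R,5E)-7-oxo-7-[2-(trimethylsilyl)ethoxy]hept-5-en-2-yl}phenyl]-8-oxoocta-2,4,6-trienoate F13. Bu4NF (THF, 0 °C, then pH 4 buffer) releases both acids to give 15.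

**Further compounds**

F1 | step 9 | methyl (2Z,4Z,6E)-7-(dicyclohexylboranyl)hepta-2,4,6-trienoate | COC(=O)/C=C\C=C/C=C/B(C1CCCCC1)C1CCCCC1
F2 | step 9 | ethyl[(1E,3Z,5Z)-7-methoxy-7-oxohepta-1,3,5-trien-1-yl]zinc | CC[Zn]/C=C/C=C\C=C/C(=O)OC
F3 | step 9 | methyl (2Z,4Z,6E)-8-hydroxy-8-{2-hydroxy-5-methoxy-3-[(2R,5E)-7-methoxy-7-oxohept-5-en-2-yl]phenyl}octa-2,4,6-trienoate (both C8 epimers) | COc1cc(C(O)/C=C/C=C\C=C/C(=O)OC)c(O)c([C@H](C)CC/C=C/C(=O)OC)c1
F4 | step 3 | ethyl (3R)-3-[5-methoxy-2-(methoxymethoxy)phenyl]butanoate | COc1ccc(OCOC)c([C@H](C)CC(=O)OCC)c1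
F5 | step 3 | (3R)-3-[5-methoxy-2-(methoxymethoxy)phenyl]butan-1-ol | COc1ccc(OCOC)c([C@H](C)CCO)c1
F6 | step 3 | 2-[(2R)-4-iodobutan-2-yl]-4-methoxy-1-(methoxymethoxy)benzene | COc1ccc(OCOC)c([C@H](C)CCI)c1
F7 | step 3 | {(3R)-3-[5-methoxy-2-(methoxymethoxy)phenyl]butyl}zinc iodide | COc1ccc(OCOC)c([C@H](C)CC[Zn]I)c1
F8 | step 10 | 2-(trimethylsilyl)ethyl (2E,6R)-6-[5-methoxy-2-(methoxymethoxy)phenyl]hept-2-enoate | COc1ccc(OCOC)c([C@H](C)CC/C=C/C(=O)OCC[Si](C)(C)C)c1
F9 | step 10 | 2-(trimethylsilyl)ethyl (2E,6R)-6-(2-hydroxy-5-methoxyphenyl)hept-2-enoate | COc1ccc(O)c([C@H](C)CC/C=C/C(=O)OCC[Si](C)(C)C)c1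
F10 | step 10 | 2-(trimethylsilyl)ethyl (2E,6R)-6-(3-formyl-2-hydroxy-5-methoxyphenyl)hept-2-enoate | COc1cc(C=O)c(O)c([C@H](C)CC/C=C/C(=O)OCC[Si](C)(C)C)c1
F11 | step 10 | 2-(trimethylsilyl)ethyl (2Z,4Z)-5-iodopenta-2,4-dienoate | C[Si](C)(C)CCOC(=O)/C=C\C=C/I
F12 | step 10 | 2-(trimethylsilyl)ethyl (2Z,4Z)-hepta-2,4-dien-6-ynoate | C[Si](C)(C)CCOC(=O)/C=C\C=C/C#C
F13 | step 10 | 2-(trimethylsilyl)ethyl (2Z,4Z,6E)-8-[2-hydroxy-5-methoxy-3-{(2R,5E)-7-oxo-7-[2-(trimethylsilyl)ethoxy]hept-5-en-2-yl}phenyl]-8-oxoocta-2,4,6-trienoate | COc1cc(C(=O)/C=C/C=C\C=C/C(=O)OCC[Si](C)(C)C)c(O)c([C@H](C)CC/C=C/C(=O)OCC[Si](C)(C)C)c1
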